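**Plan**
1. The retrosynthesis first cuts the side-chain CH2–CH2 bond C1′–C2′ (C1′ is the CH2 on ring carbon C4 of the furan-2(5H)-one). The ring is then cut at C3=C4 and O1–C2 (Wittig olefination, lactonisation), and the chain at the CH2–CH2 bond next to the carbinol carbon (epoxide opening).
2. Enabling feature: C1′ is the unsubstituted end of the allyl unit C1′–C4=C3 of the butenolide. The other end, C3, is fully substituted (CH3, C2=O, C4) and the alkene is conjugated to the C2 lactone carbonyl, so an allyl–nickel intermediate should couple at C1′ and return the tetrasubstituted C3=C4 bond intact.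
3. Second feature: C4 carries two CH2 groups (ring C5–O and C1′). The ring can therefore come in one step from symmetrical 1,3-dihydroxyacetone with no alkene-geometry problem, and the spare arm becomes the allylic bromide.
4. Forward order: furanone ring (steps 1–2), then the chain with its stereocentre, acetate and terminal bromide (steps 3–5). The two are joined last (step 6), which gives the target directly without protecting groups.
5. Stereochemistry: the only stereocentre, (S) at the acetoxy carbon, comes from (S)-propylene oxide, opened at its CH2 so that the C–O centre is never touched.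

Key step: step 6

Remark: 1,3-dihydroxyacetone is charged as its commercial dimer, which dissociates to the monomer under the conditions of step 1; the monomer is the species numbered 1.

**Route**

Step 1
Reactants: 1 1,3-dihydroxyacetone; 2 ethyl 2-(triphenylphosphoranylidene)propanoate
Product: 4 4-(hydroxymethyl)-3-methylfuran-2(5H)-one, via diol ester 3 (not isolated)
Conditions: MeCN, 70 °C; then TsOH·H2O (cat.), rt
Reagents that add atoms: none
Why: Wittig olefination of the activated α,α′-dihydroxy ketone by the stabilised ylide should give diol ester 3, which lactonises because one of its two identical CH2OH arms is necessarily cis to the ester, so the tetrasubstituted C3=C4 bond needs no geometry control.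

Step 2
Reactants: 4 4-(hydroxymethyl)-3-methylfuran-2(5H)-one
Product: 5 4-(bromomethyl)-3-methylfuran-2(5H)-one
Conditions: CBr4, PPh3, CH2Cl2, 0 °C
Reagents that add atoms: carbon tetrabromide, BrC(Br)(Br)Br
Why: Appel bromination of the primary allylic alcohol (SN2 on the alkoxyphosphonium ion) runs under neutral conditions that should leave the base-sensitive butenolide untouched.

Step 3
Reactants: 6 12-bromododec-1-ene; 7 (S)-2-methyloxirane ((S)-propylene oxide)
Product: 9 (S)-pentadec-14-en-2-ol, via Grignard reagent 8 (not isolated)
Conditions: Mg, THF, 40 °C; then CuI (5 mol %), 7, −30 → 0 °C; H2O quench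
Reagents that add atoms: none
Why: Copper-catalysed Grignard opening of the epoxide takes place by SN2 attack at the unsubstituted CH2, so the C–O stereocentre of 7 is carried unchanged into C2 of 9 as (S).

Step 4
Reactants: 9 (S)-pentadec-14-en-2-ol
Product: 10 (S)-pentadec-14-en-2-yl acetate
Conditions: Ac2O, pyridine, DMAP (cat.), CH2Cl2, rt
Reagents that add atoms: acetic anhydride, CC(=O)OC(C)=O
Why: DMAP-catalysed O-acylation does not break the C–O bond at the stereocentre, so the configuration is retained.

Step 5
Reactants: 10 (S)-pentadec-14-en-2-yl acetate
Product: 11 (S)-15-bromopentadecan-2-yl acetate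
Conditions: HBr (g), dibenzoyl peroxide (5 mol %), hexane, 0 °C
Reagents that add atoms: hydrogen bromide, Br
Why: Peroxide-initiated radical-chain hydrobromination should place bromine on the terminal carbon (anti-Markovnikov; Br• adds to CH2, the secondary radical abstracts H from HBr), and the apolar solvent and low temperature disfavour ionic addition and acetate cleavage.

Step 6
Reactants: 11 (S)-15-bromopentadecan-2-yl acetate; 5 4-(bromomethyl)-3-methylfuran-2(5H)-one
Product: 13 [(2S)-16-(4-methyl-5-oxo-2,5-dihydrofuran-3-yl)hexadecan-2-yl] acetate (the target), via alkylzinc bromide 12 (not isolated)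
Conditions: Zn dust (1.5 equiv), I2 (5 mol %), DMA, 80 °C; filter from excess Zn; then 5 (0.75 equiv), NiCl2·glyme (5 mol %), pybox ligand (6 mol %), DMA, 0 °C → rt
Reagents that add atoms: none
Why: Zinc inserts into the primary C–Br bond of 11 to give alkylzinc 12, which transmetalates to nickel; the nickel activates the allylic C–Br bond of 5 to an allylnickel species delocalised over C1′–C4–C3, and C(sp3)–C(sp3) reductive elimination at the C1′ terminus forms the C1′–C2′ bond. The closest known reaction type is the nickel/pybox-catalysed Negishi cross-coupling of alkylzinc halides with allylic halides. No ring is closed and no stereocentre is formed; the (S) centre lies thirteen CH2 groups away and is not involved. Regioselectivity for C1′ over C3 is needed and should follow because C3 is fully substituted (CH3, C2 carbonyl, C4) and bond formation at C1′ keeps the C3=C4–C2=O conjugation. Chemoselectivity towards the lactone, the acetate and conjugate addition is needed and should follow from the low basicity and nucleophilicity of an alkylzinc halide and from the tetrasubstituted, β,β-disubstituted enoate. Cross- over homo-coupling is needed and is favoured by preforming 12, removing zinc metal before 5 is added, and using 12 in excess.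

**Compound list**
1 | 1,3-dihydroxyacetone (charged as its dimer) | OCC(=O)CO | starting material
2 | ethyl 2-(triphenylphosphoranylidene)propanoate | CCOC(=O)C(C)=P(c1ccccc1)(c1ccccc1)c1ccccc1 | starting material
3 | ethyl 4-hydroxy-3-(hydroxymethyl)-2-methylbut-2-enoate | CCOC(=O)C(C)=C(CO)CO | intermediate (not isolated)
4 | 4-(hydroxymethyl)-3-methylfuran-2(5H)-one | OCC1=C(C)C(=O)OC1 | intermediate
5 | 4-(bromomethyl)-3-methylfuran-2(5H)-one | BrCC1=C(C)C(=O)OC1 | intermediate
6 | 12-bromododec-1-ene | C=CCCCCCCCCCCBr | starting material
7 | (S)-2-methyloxirane | C[C@H]1CO1 | starting material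
8 | dodec-11-en-1-ylmagnesium bromide | C=CCCCCCCCCCC[Mg]Br | intermediate (not isolated)
9 | (S)-pentadec-14-en-2-ol | C[C@H](O)CCCCCCCCCCCC=C | intermediate
10 | (S)-pentadec-14-en-2-yl acetate | CC(=O)O[C@@H](C)CCCCCCCCCCCC=C | intermediate
11 | (S)-15-bromopentadecan-2-yl acetate | CC(=O)O[C@@H](C)CCCCCCCCCCCCCBr | intermediate
12 | [(14S)-14-acetoxypentadecyl]zinc bromide | CC(=O)O[C@@H](C)CCCCCCCCCCCCC[Zn]Br | intermediate (not isolated)
13 | [(2S)-16-(4-methyl-5-oxo-2,5-dihydrofuran-3-yl)hexadecan-2-yl] acetate | CC(=O)O[C@@H](C)CCCCCCCCCCCCCCC1=C(C)C(=O)OC1 | target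

**Summary**
Total step count: 6. Longest linear sequence: 4 steps (steps 3, 4, 5, 6); the furanone branch (steps 1, 2) joins at step 6.

**Steps most likely to fail, with fallbacks**

Step 6. Possible failures are homo-coupling of the allyl partner, C–C bond formation at the hindered C3 terminus of the allyl unit, and protodezincation of the alkylzinc before it couples. The fallback replaces the sp3–sp3 coupling by olefination and reduction; it sets out from 11 and 5 and comes back at 13. Kornblum oxidation of 11 (NaHCO3, DMSO, 110 °C) should give (S)-15-oxopentadecan-2-yl acetate F1. Bromide 5 with PPh3 (toluene, 60 °C) should give [(4-methyl-5-oxo-2,5-dihydrofuran-3-yl)methyl]triphenylphosphonium bromide F2. Wittig reaction of the vinylogously stabilised ylide of F2 (K2CO3, 18-crown-6 cat., CH2Cl2, rt) with F1 should form the C1′=C2′ alkene in (S)-16-(4-methyl-5-oxo-2,5-dihydrofuran-3-yl)hexadec-15-en-2-yl acetate F3, as an E/Z mixture that is of no consequence. Diimide (TsNHNH2, NaOAc, DME/H2O, 80 °C) should then saturate only this disubstituted alkene, the tetrasubstituted ring alkene being inert, and give 13.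

Step 1. Possible failures are slow olefination of a ketone by an α-branched stabilised ylide, with base-induced ketose–aldose isomerisation and self-condensation of the ketone competing. The fallback sets out from 1 and comes back at 4. Silylation of 1 (TBSCl, imidazole, DMF) should give 1,3-bis[(tert-butyldimethylsilyl)oxy]propan-2-one F4. Horner–Wadsworth–Emmons reaction with triethyl 2-phosphonopropionate (NaH, THF, 0 °C → rt) should give ethyl 4-[(tert-butyldimethylsilyl)oxy]-3-{[(tert-butyldimethylsilyl)oxy]methyl}-2-methylbut-2-enoate F5. Aqueous HCl in THF/MeOH should remove both silyl groups and close the lactone to 4.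

Step 5. Possible failures are ionic (Markovnikov) addition competing with the radical chain, and acid-promoted cleavage or substitution of the secondary acetate. The fallback sets out from 10 and comes back at 11. Hydroboration with 9-BBN (THF, 0 °C → rt) and mild oxidation (NaBO3·4H2O, H2O, rt), which spares the acetate, should give (S)-15-hydroxypentadecan-2-yl acetate F6. Appel bromination (CBr4, PPh3, CH2Cl2, 0 °C) should then give 11.

**Further compounds**
F1 | step 6 | (S)-15-oxopentadecan-2-yl acetate | CC(=O)O[C@@H](C)CCCCCCCCCCCCC=O
F2 | step 6 | [(4-methyl-5-oxo-2,5-dihydrofuran-3-yl)methyl]triphenylphosphonium bromide | O=C1OCC(C[P+](c2ccccc2)(c2ccccc2)c2ccccc2)=C1C.[Br-]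
F3 | step 6 | (S)-16-(4-methyl-5-oxo-2,5-dihydrofuran-3-yl)hexadec-15-en-2-yl acetate (E/Z mixture) | CC(=O)O[C@@H](C)CCCCCCCCCCCCC=CC1=C(C)C(=O)OC1
F4 | step 1 | 1,3-bis[(tert-butyldimethylsilyl)oxy]propan-2-one | CC(C)(C)[Si](C)(C)OCC(=O)CO[Si](C)(C)C(C)(C)C
F5 | step 1 | ethyl 4-[(tert-butyldimethylsilyl)oxy]-3-{[(tert-butyldimethylsilyl)oxy]methyl}-2-methylbut-2-enoate | CCOC(=O)C(C)=C(CO[Si](C)(C)C(C)(C)C)CO[Si](C)(C)C(C)(C)C
F6 | step 5 | (S)-15-hydroxypentadecan-2-yl acetate | CC(=O)O[C@@H](C)CCCCCCCCCCCCCO
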